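**Retrosynthetic overview** (target positions in azulene numbering: C-3 carbinol with isopropyl, C-3a/C-8a ring fusion, C-4 aroyl ester, C-6=C-7, C-8 isovalerate)
1. The two esters go on last: C-8 isovalerate after a reagent-controlled reduction of a C-8 enone, then the C-4 4-acetoxybenzoate and deacetylation.
2. Key disconnection C-7–C-8: the 3-methylcyclohept-2-enone ring is traced back to a cis-bicyclo[3.2.0]heptan-6-one; a C-7 alkenyl radical adds to the C-8 carbonyl and the C-4–C-8 bond breaks (three-carbon ring expansion, four- to seven-membered).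
3. Enabling feature: the strained four-membered ring C-8(=O)–C-8a–C-3a–C-4, whose α-carbon C-4 carries a silyloxy group and the (E)-3-iodo-2-methylallyl arm (C-5, C-6, C-7).
4. The bicycle comes from an acyclic dienamide by an auxiliary-controlled intramolecular keteniminium–diene [2+2] cycloaddition; the dienoate comes from a Johnson–Claisen rearrangement of a divinyl carbinol; 3-OH is added afterwards by exo-selective Mukaiyama hydration of C-2=C-3.
5. Ring order: five-membered ring (C-1, C-2, C-3, C-3a, C-8a) and four-membered ring together in step 5; seven-membered ring in step 11 at the expense of the four-membered ring.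

Key step: step 11

Remark: the SMILES is read as the cis-fused (3S,3aS,4R,8R,8aR) isomer: H-3a, the C-8a methyl, 3-OH and the 8-acyloxy group on one face, the isopropyl and 4-aroyloxy groups on the other.
The enantiomer of the trans-pyrrolidine auxiliary that induces the (1S,5R) sense in step 5 is the one used.
Atom labels in the text are target positions; systematic names of the bicyclo[3.2.0]heptanes use their own numbering.

**Step 1**
Reactants: 1 ethyl 2-methylpropanoate; 2 vinylmagnesium bromide
Product: 3 3-(propan-2-yl)penta-1,4-dien-3-ol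
Conditions: 2 (2.3 equiv), CeCl3, THF, −78 → 0 °C; then aq. NH4Cl
Reagents that add atoms: none
Why: double 1,2-addition of the Grignard reagent to the ester (CeCl3 suppresses conjugate addition to the intermediate vinyl ketone) should give the tertiary carbinol, which has no stereocentre because its two vinyl groups are identical.

**Step 2**
Reactants: 3 3-(propan-2-yl)penta-1,4-dien-3-ol; 4 triethyl orthopropionate
Product: 6 ethyl (2RS,4Z)-2-methyl-5-(propan-2-yl)hepta-4,6-dienoate, via mixed ketene acetal 5 (not isolated)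
Conditions: 4 (excess), EtCO2H (cat.), 140 °C, EtOH distilled off
Reagents that add atoms: none
Why: Johnson–Claisen rearrangement forms C-1–C-8a; in the chair transition state the bulkier isopropyl group should sit pseudo-equatorial, which places the new chain cis to the remaining vinyl group ((4Z)-diene, needed in step 5), and the C-2 epimers both converge in step 5.

**Step 3**
Reactants: 6 ethyl (2RS,4Z)-2-methyl-5-(propan-2-yl)hepta-4,6-dienoate
Product: 7 (2RS,4Z)-2-methyl-5-(propan-2-yl)hepta-4,6-dienoic acid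
Conditions: LiOH, THF/MeOH/H2O, rt; then aq. HCl
Reagents that add atoms: lithium hydroxide [Li+].[OH-]
Why: ester saponification, which touches neither the diene nor its geometry.

**Step 4**
Reactants: 7 (2RS,4Z)-2-methyl-5-(propan-2-yl)hepta-4,6-dienoic acid; 8 trans-2,5-dimethylpyrrolidine (enantiomer chosen for the configuration of 13)
Product: 10 (2RS,4Z)-1-(trans-2,5-dimethylpyrrolidin-1-yl)-2-methyl-5-(propan-2-yl)hepta-4,6-dien-1-one, via acid chloride 9 (not isolated)
Conditions: (COCl)2, DMF (cat.), CH2Cl2, 0 °C → rt; then 8, pyridine, DMAP (cat.), CH2Cl2, −20 → 0 °C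
Reagents that add atoms: none
Why: amide formation through the acid chloride, with pyridine in place of a trialkylamine so that no ketene (and no uncontrolled [2+2]) forms; the C2-symmetric amine gives a single keteniminium geometry later.

**Step 5**
Reactants: 10 (2RS,4Z)-1-(trans-2,5-dimethylpyrrolidin-1-yl)-2-methyl-5-(propan-2-yl)hepta-4,6-dien-1-one
Product: 13 (1S,5R)-5-methyl-2-(propan-2-yl)bicyclo[3.2.0]hept-2-en-6-one, via keteniminium triflate 11 (not isolated), via cyclobutaniminium triflate 12 (not isolated)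
Conditions: Tf2O, 2,4,6-collidine, ClCH2CH2Cl, −20 → 60 °C; then aq. NaHCO3, rt
Reagents that add atoms: water O
Why: intramolecular keteniminium–alkene [2+2] cycloaddition (chiral-auxiliary variant): the electrophilic C-8 bonds to the terminal diene carbon C-4 while C-8a closes the five-membered ring on C-3a, which can only give the cis-fused bicycle, and the C2-symmetric pyrrolidine shields one face of the keteniminium ion and so sets C-8a and C-3a together.

**Step 6**
Reactants: 13 (1S,5R)-5-methyl-2-(propan-2-yl)bicyclo[3.2.0]hept-2-en-6-one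
Product: 14 (1R,2S,5R)-2-hydroxy-5-methyl-2-(propan-2-yl)bicyclo[3.2.0]heptan-6-one
Conditions: Co(acac)2 (cat.), PhSiH3, O2 (1 atm), THF/iPrOH, 0 °C → rt
Reagents that add atoms: dioxygen O=O
Why: Mukaiyama hydration: hydrogen-atom transfer to C-2 gives the tertiary C-3 radical (Markovnikov), which should be trapped by O2 on the convex (exo) face away from the four-membered ring, so that 3-OH is cis to H-3a and the isopropyl group is endo, as in the target.

**Step 7**
Reactants: 14 (1R,2S,5R)-2-hydroxy-5-methyl-2-(propan-2-yl)bicyclo[3.2.0]heptan-6-one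
Product: 17 (1S,2S,5R,7R)-5-methyl-2-(propan-2-yl)-2,7-bis(triethylsilyloxy)bicyclo[3.2.0]heptan-6-one, via dipotassium enolate alkoxide 15 (not isolated), via dipotassium keto dialkoxide 16 (not isolated)
Conditions: KN(SiMe3)2 (2.3 equiv), THF, −78 °C; 2-(phenylsulfonyl)-3-phenyloxaziridine, −78 °C; then Et3SiCl (3 equiv), −78 → 0 °C
Reagents that add atoms: 2-(phenylsulfonyl)-3-phenyloxaziridine O=S(=O)(c1ccccc1)N1OC1c1ccccc1; chlorotriethylsilane CC[Si](Cl)(CC)CC
Why: enolate oxidation with an N-sulfonyloxaziridine: only C-4 can be enolised (C-8a is quaternary), the oxidant should enter from the exo face (this configuration is erased in step 11), and both potassium alkoxides are then silylated.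

**Step 8**
Reactants: 18 prop-2-yn-1-ol
Product: 20 (2E)-3-iodo-2-methylprop-2-en-1-ol, via alkenylalane 19 (not isolated)
Conditions: Me3Al (3 equiv), Cp2ZrCl2 (0.25 equiv), CH2Cl2, 0 °C → rt; then I2, THF, −30 → 0 °C; aq. K2CO3
Reagents that add atoms: trimethylaluminium C[Al](C)C; iodine [I][I]
Why: zirconium-catalysed carboalumination (Negishi) adds methyl and aluminium syn across the alkyne, and iodinolysis with retention gives the E-alkenyl iodide.

**Step 9**
Reactants: 20 (2E)-3-iodo-2-methylprop-2-en-1-ol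
Product: 21 (1E)-3-bromo-1-iodo-2-methylprop-1-ene
Conditions: CBr4, PPh3, CH2Cl2, 0 °C
Reagents that add atoms: tetrabromomethane BrC(Br)(Br)Br
Why: Appel bromination of the primary allylic alcohol, which leaves the alkenyl iodide untouched.

**Step 10**
Reactants: 17 (1S,2S,5R,7R)-5-methyl-2-(propan-2-yl)-2,7-bis(triethylsilyloxy)bicyclo[3.2.0]heptan-6-one; 21 (1E)-3-bromo-1-iodo-2-methylprop-1-ene
Product: 23 (1R,2S,5R,7S)-7-[(2E)-3-iodo-2-methylprop-2-en-1-yl]-5-methyl-2-(propan-2-yl)-2,7-bis(triethylsilyloxy)bicyclo[3.2.0]heptan-6-one, via potassium enolate 22 (not isolated)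
Conditions: KN(SiMe3)2, THF, −78 °C; then 21, DMPU, −78 → −20 °C
Reagents that add atoms: none
Why: C-alkylation of the α-silyloxy ketone enolate by SN2 at the allylic bromide, expected from the exo face so that the iodoalkenyl arm lies exo, next to the carbonyl face it must reach in step 11.

**Step 11**
Reactants: 23 (1R,2S,5R,7S)-7-[(2E)-3-iodo-2-methylprop-2-en-1-yl]-5-methyl-2-(propan-2-yl)-2,7-bis(triethylsilyloxy)bicyclo[3.2.0]heptan-6-one
Product: 27 (3S,3aS,4R,8aR)-6,8a-dimethyl-3-(propan-2-yl)-3,4-bis(triethylsilyloxy)-2,3,3a,4,5,8a-hexahydroazulen-8(1H)-one, via alkenyl radical 24 (not isolated), via alkoxyl radical 25 (not isolated), via silyloxyalkyl radical 26 (not isolated)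
Conditions: Bu3SnH (1.3 equiv, syringe pump), AIBN (cat.), PhH (0.005 M), 80 °C
Reagents that add atoms: none
Why: Bu3Sn• abstracts iodine from 23 to give alkenyl radical 24, a bent σ-radical that inverts freely (so the E-iodide suffices) and adds 5-exo-trig to the strained cyclobutanone carbonyl, forming C-7–C-8 and closing a transient cyclopentene ring (C-4, C-5, C-6, C-7, C-8) in alkoxyl radical 25. β-Scission of the C-4–C-8 bond shared by the four- and five-membered rings then merges them into the seven-membered ring, whose only new bond is C-7–C-8, and unveils the 3-methylcyclohept-2-enone with the C-6=C-7 alkene already in place. The closest known reaction type is the Dowd–Beckwith radical ring expansion of fused cyclobutanones that carry a haloalkyl or haloalkenyl arm on the α-carbon. The step needs scission of C-4–C-8 and not of C-8–C-8a: the silyloxy group on C-4 stabilises radical 26, and only this cleavage releases the strain of both small rings. The one new stereocentre, C-4, is set when 26 takes a hydrogen atom from Bu3SnH on the convex face (that of H-3a and the angular methyl, away from C-3 and its isopropyl group), which leaves the silyloxy group on the concave face as the target requires; C-3, C-3a and C-8a are untouched and the cis ring fusion is inherited from the bicyclo[3.2.0]heptane.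

**Step 12**
Reactants: 27 (3S,3aS,4R,8aR)-6,8a-dimethyl-3-(propan-2-yl)-3,4-bis(triethylsilyloxy)-2,3,3a,4,5,8a-hexahydroazulen-8(1H)-one
Product: 28 (3S,3aS,4R,8R,8aR)-6,8a-dimethyl-3-(propan-2-yl)-3,4-bis(triethylsilyloxy)-1,2,3,3a,4,5,8,8a-octahydroazulen-8-ol
Conditions: (S)-2-methyl-CBS-oxazaborolidine (0.5 equiv), catecholborane, toluene, −78 °C; then MeOH, H2O
Reagents that add atoms: none
Why: Corey–Bakshi–Shibata reduction (1,2-selective with catecholborane): with the fully substituted C-8a flank as the large group, the (S)-catalyst should deliver hydride to the face that gives the (8R)-alcohol, hydroxyl cis to the angular methyl.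

**Step 13**
Reactants: 28 (3S,3aS,4R,8R,8aR)-6,8a-dimethyl-3-(propan-2-yl)-3,4-bis(triethylsilyloxy)-1,2,3,3a,4,5,8,8a-octahydroazulen-8-ol; 29 3-methylbutanoyl chloride
Product: 30 (3S,3aS,4R,8R,8aR)-6,8a-dimethyl-3-(propan-2-yl)-3,4-bis(triethylsilyloxy)-1,2,3,3a,4,5,8,8a-octahydroazulen-8-yl 3-methylbutanoate
Conditions: 29, DMAP, pyridine, CH2Cl2, 0 °C → rt
Reagents that add atoms: none
Why: DMAP-catalysed acylation of the only free hydroxyl group, with retention at C-8.

**Step 14**
Reactants: 30 (3S,3aS,4R,8R,8aR)-6,8a-dimethyl-3-(propan-2-yl)-3,4-bis(triethylsilyloxy)-1,2,3,3a,4,5,8,8a-octahydroazulen-8-yl 3-methylbutanoate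
Product: 31 (3S,3aS,4R,8R,8aR)-3,4-dihydroxy-6,8a-dimethyl-3-(propan-2-yl)-1,2,3,3a,4,5,8,8a-octahydroazulen-8-yl 3-methylbutanoate
Conditions: HF·pyridine, pyridine, THF, 0 °C → rt
Reagents that add atoms: none
Why: fluoride-mediated cleavage of both triethylsilyl ethers under buffered conditions that should leave the allylic ester in place.

**Step 15**
Reactants: 31 (3S,3aS,4R,8R,8aR)-3,4-dihydroxy-6,8a-dimethyl-3-(propan-2-yl)-1,2,3,3a,4,5,8,8a-octahydroazulen-8-yl 3-methylbutanoate; 32 4-(chlorocarbonyl)phenyl acetate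
Product: 33 (3S,3aS,4R,8R,8aR)-3-hydroxy-6,8a-dimethyl-8-(3-methylbutanoyloxy)-3-(propan-2-yl)-1,2,3,3a,4,5,8,8a-octahydroazulen-4-yl 4-acetoxybenzoate
Conditions: 32 (1.2 equiv), Et3N, DMAP (cat.), CH2Cl2, 0 °C
Reagents that add atoms: none
Why: DMAP-catalysed acylation in which the secondary C-4 hydroxyl should react well ahead of the hindered tertiary C-3 hydroxyl.

**Step 16**
Reactants: 33 (3S,3aS,4R,8R,8aR)-3-hydroxy-6,8a-dimethyl-8-(3-methylbutanoyloxy)-3-(propan-2-yl)-1,2,3,3a,4,5,8,8a-octahydroazulen-4-yl 4-acetoxybenzoate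
Product: 34 (3S,3aS,4R,8R,8aR)-3-hydroxy-6,8a-dimethyl-8-(3-methylbutanoyloxy)-3-(propan-2-yl)-1,2,3,3a,4,5,8,8a-octahydroazulen-4-yl 4-hydroxybenzoate (CNP0086724.1)
Conditions: NH4OAc, MeOH/H2O (4:1), rt
Reagents that add atoms: none
Why: mild transesterification; the phenyl acetate is far more electrophilic than the two alkyl esters, so only it should be cleaved.

**Compound list**
1 | ethyl 2-methylpropanoate | CCOC(=O)C(C)C | starting material
2 | vinylmagnesium bromide | C=C[Mg]Br | starting material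
3 | 3-(propan-2-yl)penta-1,4-dien-3-ol | C=CC(O)(C=C)C(C)C | intermediate
4 | triethyl orthopropionate (1,1,1-triethoxypropane) | CCC(OCC)(OCC)OCC | starting material
5 | mixed ketene acetal, 3-[(1-ethoxyprop-1-en-1-yl)oxy]-3-(propan-2-yl)penta-1,4-diene | CC=C(OCC)OC(C=C)(C=C)C(C)C | intermediate
6 | ethyl (2RS,4Z)-2-methyl-5-(propan-2-yl)hepta-4,6-dienoate | CCOC(=O)C(C)C/C=C(\C=C)C(C)C | intermediate
7 | (2RS,4Z)-2-methyl-5-(propan-2-yl)hepta-4,6-dienoic acid | OC(=O)C(C)C/C=C(\C=C)C(C)C | intermediate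
8 | trans-2,5-dimethylpyrrolidine (one enantiomer; hand of the auxiliary not drawn here or in 10–12) | CC1CCC(C)N1 | starting material
9 | (2RS,4Z)-2-methyl-5-(propan-2-yl)hepta-4,6-dienoyl chloride | ClC(=O)C(C)C/C=C(\C=C)C(C)C | intermediate
10 | (2RS,4Z)-1-(trans-2,5-dimethylpyrrolidin-1-yl)-2-methyl-5-(propan-2-yl)hepta-4,6-dien-1-one | CC1CCC(C)N1C(=O)C(C)C/C=C(\C=C)C(C)C | intermediate
11 | keteniminium triflate from 10 (N-alkenylidene-trans-2,5-dimethylpyrrolidinium trifluoromethanesulfonate) | CC1CCC(C)[N+]1=C=C(C)C/C=C(\C=C)C(C)C.[O-]S(=O)(=O)C(F)(F)F | intermediate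
12 | cyclobutaniminium triflate (iminium salt of 13 with the auxiliary) | CC1CCC(C)[N+]1=C1[C@]2(C)CC=C(C(C)C)[C@@H]2C1.[O-]S(=O)(=O)C(F)(F)F | intermediate
13 | (1S,5R)-5-methyl-2-(propan-2-yl)bicyclo[3.2.0]hept-2-en-6-one | O=C1[C@]2(C)CC=C(C(C)C)[C@@H]2C1 | intermediate
14 | (1R,2S,5R)-2-hydroxy-5-methyl-2-(propan-2-yl)bicyclo[3.2.0]heptan-6-one (2-exo-OH) | O=C1[C@]2(C)CC[C@](O)(C(C)C)[C@@H]2C1 | intermediate
15 | dipotassium enolate alkoxide of 14 | [K+].[K+].[O-]C=1[C@]2(C)CC[C@]([O-])(C(C)C)[C@@H]2C=1 | intermediate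
16 | dipotassium 2,7-dioxido derivative of the 7-exo-hydroxy ketone | [K+].[K+].O=C1[C@]2(C)CC[C@]([O-])(C(C)C)[C@@H]2[C@H]1[O-] | intermediate
17 | (1S,2S,5R,7R)-5-methyl-2-(propan-2-yl)-2,7-bis(triethylsilyloxy)bicyclo[3.2.0]heptan-6-one | O=C1[C@]2(C)CC[C@](O[Si](CC)(CC)CC)(C(C)C)[C@@H]2[C@H]1O[Si](CC)(CC)CC | intermediate
18 | prop-2-yn-1-ol | C#CCO | starting material
19 | alkenylalane, dimethylaluminium (2E)-3-(dimethylalumanyl)-2-methylprop-2-en-1-olate | C[Al](C)OC/C(C)=C/[Al](C)C | intermediate
20 | (2E)-3-iodo-2-methylprop-2-en-1-ol | OC/C(C)=C/I | intermediate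
21 | (1E)-3-bromo-1-iodo-2-methylprop-1-ene | BrC/C(C)=C/I | intermediate
22 | potassium enolate of 17 | [K+].[O-]C=1[C@]2(C)CC[C@](O[Si](CC)(CC)CC)(C(C)C)[C@@H]2C=1O[Si](CC)(CC)CC | intermediate
23 | (1R,2S,5R,7S)-7-[(2E)-3-iodo-2-methylprop-2-en-1-yl]-5-methyl-2-(propan-2-yl)-2,7-bis(triethylsilyloxy)bicyclo[3.2.0]heptan-6-one (arm exo) | O=C1[C@]2(C)CC[C@](O[Si](CC)(CC)CC)(C(C)C)[C@@H]2[C@@]1(O[Si](CC)(CC)CC)C/C(C)=C/I | intermediate
24 | alkenyl radical from 23 (iodine removed from C-7) | O=C1[C@]2(C)CC[C@](O[Si](CC)(CC)CC)(C(C)C)[C@@H]2[C@@]1(O[Si](CC)(CC)CC)CC(C)=[CH] | intermediate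
25 | tricyclic alkoxyl radical (C-7–C-8 bond formed, cyclopentene fused to the four-membered ring) | CC1=C[C@@]2([O])[C@]3(C)CC[C@](O[Si](CC)(CC)CC)(C(C)C)[C@@H]3[C@@]2(O[Si](CC)(CC)CC)C1 | intermediate
26 | ring-expanded C-4 silyloxyalkyl radical | CC1=CC(=O)[C@]2(C)CC[C@](O[Si](CC)(CC)CC)(C(C)C)[C@@H]2[C](O[Si](CC)(CC)CC)C1 | intermediate
27 | (3S,3aS,4R,8aR)-6,8a-dimethyl-3-(propan-2-yl)-3,4-bis(triethylsilyloxy)-2,3,3a,4,5,8a-hexahydroazulen-8(1H)-one | CC1=CC(=O)[C@]2(C)CC[C@](O[Si](CC)(CC)CC)(C(C)C)[C@@H]2[C@H](O[Si](CC)(CC)CC)C1 | intermediate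
28 | (3S,3aS,4R,8R,8aR)-6,8a-dimethyl-3-(propan-2-yl)-3,4-bis(triethylsilyloxy)-1,2,3,3a,4,5,8,8a-octahydroazulen-8-ol | CC1=C[C@@H](O)[C@]2(C)CC[C@](O[Si](CC)(CC)CC)(C(C)C)[C@@H]2[C@H](O[Si](CC)(CC)CC)C1 | intermediate
29 | 3-methylbutanoyl chloride | CC(C)CC(Cl)=O | starting material
30 | (3S,3aS,4R,8R,8aR)-6,8a-dimethyl-3-(propan-2-yl)-3,4-bis(triethylsilyloxy)-1,2,3,3a,4,5,8,8a-octahydroazulen-8-yl 3-methylbutanoate | CC1=C[C@@H](OC(=O)CC(C)C)[C@]2(C)CC[C@](O[Si](CC)(CC)CC)(C(C)C)[C@@H]2[C@H](O[Si](CC)(CC)CC)C1 | intermediate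
31 | (3S,3aS,4R,8R,8aR)-3,4-dihydroxy-6,8a-dimethyl-3-(propan-2-yl)-1,2,3,3a,4,5,8,8a-octahydroazulen-8-yl 3-methylbutanoate | CC1=C[C@@H](OC(=O)CC(C)C)[C@]2(C)CC[C@](O)(C(C)C)[C@@H]2[C@H](O)C1 | intermediate
32 | 4-(chlorocarbonyl)phenyl acetate (4-acetoxybenzoyl chloride) | CC(=O)Oc1ccc(cc1)C(Cl)=O | starting material
33 | (3S,3aS,4R,8R,8aR)-3-hydroxy-6,8a-dimethyl-8-(3-methylbutanoyloxy)-3-(propan-2-yl)-1,2,3,3a,4,5,8,8a-octahydroazulen-4-yl 4-acetoxybenzoate | CC1=C[C@@H](OC(=O)CC(C)C)[C@]2(C)CC[C@](O)(C(C)C)[C@@H]2[C@H](OC(=O)c2ccc(OC(C)=O)cc2)C1 | intermediate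
34 | (3S,3aS,4R,8R,8aR)-3-hydroxy-6,8a-dimethyl-8-(3-methylbutanoyloxy)-3-(propan-2-yl)-1,2,3,3a,4,5,8,8a-octahydroazulen-4-yl 4-hydroxybenzoate (CNP0086724.1) | CC1=C[C@@H](OC(=O)CC(C)C)[C@]2(C)CC[C@](O)(C(C)C)[C@@H]2[C@H](OC(=O)c2ccc(O)cc2)C1 | target

**Step count and risks**
Total step count: 16. Longest linear sequence: 14 (steps 1–7 and 10–16); steps 8 and 9 make the side-arm reagent 21.

The three steps most likely to fail:

Step 11 (key step). The alkenyl radical may pick up hydrogen from the stannane, or shift a hydrogen atom intramolecularly (for example from C-3a), before it reaches the carbonyl. The alkoxyl radical may also fragment toward C-8a, or the final hydrogen atom may arrive on the concave face.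

Step 5. The auxiliary may discriminate the two faces of the keteniminium ion poorly, and the diene may oligomerise under the acidic conditions. The fallback replaces auxiliary control by resolution. Setting out from 7, the acid chloride 9 with Et3N in refluxing toluene would undergo the thermal intramolecular ketene–diene [2+2] cycloaddition to the racemic bicyclic ketone F1. Ketalisation with (1R,2R)-1,2-diphenylethane-1,2-diol (PPTS, benzene, water removal) would give two diastereomeric spiroketals to be separated by chromatography or crystallisation. The (R,R)-hydrobenzoin ketal F2 of the desired enantiomer would be hydrolysed (aq. HCl, THF). The route is rejoined at 13.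

Step 6. The tertiary radical at C-3 is a cyclobutylcarbinyl radical and may open the four-membered ring toward a carbonyl-stabilised radical before it captures O2; peroxide intermediates may also over-oxidise the cyclobutanone. The fallback is polar. Setting out from 13, dimethyldioxirane (acetone, 0 °C) should epoxidise the alkene on the convex face to the exo-epoxide F3. LiEt3BH (THF, 0 °C) should open it at the secondary carbon and reduce the ketone, giving the diol F4. Dess–Martin periodinane would re-oxidise only the secondary cyclobutanol. The route is rejoined at 14.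

**Further compounds**
F1 | step 5 | racemic cis-fused 5-methyl-2-(propan-2-yl)bicyclo[3.2.0]hept-2-en-6-one (rac-13) | O=C1C2(C)CC=C(C(C)C)C2C1
F2 | step 5 | (R,R)-hydrobenzoin ketal of 13, spiro[(4R,5R)-4,5-diphenyl-1,3-dioxolane-2,6'-[(1S,5R)-5-methyl-2-(propan-2-yl)bicyclo[3.2.0]hept-2-ene]] | O1[C@H](c3ccccc3)[C@@H](c3ccccc3)OC12[C@]3(C)CC=C(C(C)C)[C@@H]3C2
F3 | step 6 | 2,3-exo-epoxide of 13 | O=C1[C@]2(C)C[C@H]3O[C@@]3(C(C)C)[C@@H]2C1
F4 | step 6 | 5-methyl-2-(propan-2-yl)bicyclo[3.2.0]heptane-2,6-diol (2-exo-OH, 6-endo-OH) | O[C@@H]1[C@]2(C)CC[C@](O)(C(C)C)[C@@H]2C1
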